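**Retrosynthetic overview**
1. Artoflavanone 16 ⇒ aryl bromide 14 + racemic cyclopropa[b]benzofuran 13. The last step makes the C2–aryl bond, the C4 ketone, the six-membered ring C and the 2S centre together.
2. Enabling feature: in ring C (O1–C2–C3–C4–C4a–C8a) the C4 carbonyl stands 1,3 to C2, and C2 bears O1. C4–C3–C2 can therefore be stored as a siloxycyclopropane fused to the five-membered ring O1–C2–C4–C4a–C8a. The trioxygenated ring A on C4 makes this unit easy to oxidise, and O1 stabilises the C2 radical that appears when the fusion bond C2–C4 breaks.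
3. 5-OH/6-prenyl ⇒ aromatic Claisen rearrangement of a 5-O-(1,1-dimethylallyl) ether, which has only one free ortho carbon. It is placed after the cyclopropanation because a zinc carbenoid would attack a prenyl group. The allyl ether comes from a propargyl ether.
4. Ring order: ring A and the five-membered O-ring are bought in 1; cyclopropane in step 4; ring C by 5→6 expansion, with ring B attached in the same operation, in step 7.

Key step: step 7

Remark: the SMILES encodes 2S. The sense of induction of the chiral ligand L* in step 7 cannot be taken from precedent; both antipodes of L* are equally accessible, and the one that leads to 2S is meant.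

**Step 1**
Reactants: 1 4,6-dimethoxybenzofuran-3(2H)-one
Product: 3 4-hydroxy-6-methoxybenzofuran-3(2H)-one, via dichloroboron aryloxide 2 (not isolated)
Conditions: BCl3 (1.2 equiv), CH2Cl2, −78 to 0 °C; then 1 M HCl
Reagents that add atoms: none
Why: Chelation-controlled Lewis-acid cleavage of an aryl methyl ether: BCl3 is held between the C3 carbonyl and the peri 4-OMe in a six-membered chelate, so chloride removes only this methyl group, while the unchelated 6-OMe and the ring ether stay.

**Step 2**
Reactants: 3 4-hydroxy-6-methoxybenzofuran-3(2H)-one; 4 3-chloro-3-methylbut-1-yne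
Product: 5 6-methoxy-4-[(2-methylbut-3-yn-2-yl)oxy]benzofuran-3(2H)-one
Conditions: 4 (1.5 equiv), DBU (1.2 equiv), CuCl2·2H2O (1 mol %), MeCN, 0 °C
Reagents that add atoms: 3-chloro-3-methylbut-1-yne C#CC(C)(C)Cl
Why: Copper-catalysed propargylic etherification of a phenol with a tertiary propargylic chloride (via a copper allenylidene), in which the phenoxide, the first site deprotonated by the single equivalent of DBU, is alkylated on oxygen at 0 °C before the C2 enolate can form.

**Step 3**
Reactants: 5 6-methoxy-4-[(2-methylbut-3-yn-2-yl)oxy]benzofuran-3(2H)-one; 6 triethylsilyl triflate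
Product: 7 6-methoxy-4-[(2-methylbut-3-yn-2-yl)oxy]-3-(triethylsilyloxy)benzofuran
Conditions: TESOTf (1.2 equiv), Et3N (2 equiv), CH2Cl2, 0 °C
Reagents that add atoms: triethylsilyl triflate CC[Si](CC)(CC)OS(=O)(=O)C(F)(F)F
Why: Soft enolisation/O-silylation of a ketone (silyl triflate and amine), driven here by the gain of benzofuran aromaticity; the tertiary propargyl ether and the alkyne C–H are untouched under these buffered conditions.

**Step 4**
Reactants: 7 6-methoxy-4-[(2-methylbut-3-yn-2-yl)oxy]-3-(triethylsilyloxy)benzofuran; 8 diiodomethane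
Product: 9 rac-4-methoxy-6-[(2-methylbut-3-yn-2-yl)oxy]-6b-(triethylsilyloxy)-1a,6b-dihydro-1H-cyclopropa[b]benzofuran (cis-fused)
Conditions: Et2Zn (3 equiv), CH2I2 (3 equiv), CH2Cl2, 0 °C to rt; pyridine quench
Reagents that add atoms: diiodomethane ICI
Why: Furukawa variant of the Simmons–Smith cyclopropanation of a silyl enol ether: the C2=C3 bond carries two oxygen donors and is the most nucleophilic π bond, the alkyne is inert to the zinc carbenoid, the concerted syn transfer can give only the cis-fused bicycle, and the racemate suffices because both stereocentres are erased in step 7.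

**Step 5**
Reactants: 9 rac-4-methoxy-6-[(2-methylbut-3-yn-2-yl)oxy]-6b-(triethylsilyloxy)-1a,6b-dihydro-1H-cyclopropa[b]benzofuran
Product: 10 rac-4-methoxy-6-[(2-methylbut-3-en-2-yl)oxy]-6b-(triethylsilyloxy)-1a,6b-dihydro-1H-cyclopropa[b]benzofuran
Conditions: H2 (1 atm), Lindlar catalyst, quinoline, EtOAc, rt
Reagents that add atoms: none
Why: Lindlar semihydrogenation of a terminal alkyne stops at the alkene on the poisoned catalyst and leaves the donor-substituted cyclopropane, the silyl ether and the arene alone.

**Step 6**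
Reactants: 10 rac-4-methoxy-6-[(2-methylbut-3-en-2-yl)oxy]-6b-(triethylsilyloxy)-1a,6b-dihydro-1H-cyclopropa[b]benzofuran; 11 N,O-bis(trimethylsilyl)acetamide (BSA)
Product: 13 rac-4-methoxy-5-(3-methylbut-2-en-1-yl)-6b-(triethylsilyloxy)-6-(trimethylsilyloxy)-1a,6b-dihydro-1H-cyclopropa[b]benzofuran, via free phenol 12 (not isolated)
Conditions: BSA (2 equiv), toluene, 110 °C
Reagents that add atoms: N,O-bis(trimethylsilyl)acetamide CC(=N[Si](C)(C)C)O[Si](C)(C)C
Why: Aromatic Claisen rearrangement ([3,3]; allyl inversion turns the tertiary 1,1-dimethylallyl ether into the linear prenyl group) can end only at C5, the single free ortho carbon, and the phenol 12 set free is capped at once by BSA, which also keeps the medium neutral for the siloxycyclopropane.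

**Step 7**
Reactants: 13 rac-4-methoxy-5-(3-methylbut-2-en-1-yl)-6b-(triethylsilyloxy)-6-(trimethylsilyloxy)-1a,6b-dihydro-1H-cyclopropa[b]benzofuran; 14 5-bromo-1,2,3-trimethoxybenzene
Product: 16 artoflavanone (2S), via O-TMS flavanone 15 (not isolated)
Conditions: 14 (1.5 equiv), 4CzIPN (3 mol %), NiBr2·glyme (10 mol %), chiral 2,2'-bis(imidazoline) L* (12 mol %), 2,6-lutidine (2 equiv), MeCN, 450 nm LEDs, 15 °C; then 0.5 M citric acid, MeOH, 0 °C
Reagents that add atoms: 5-bromo-1,2,3-trimethoxybenzene COc1cc(Br)cc(OC)c1OC
Why: Proposed new method: the excited photocatalyst takes one electron from the trioxygenated arene bound to C6b, the radical cation gives up Et3Si+ to bromide/lutidine and the strained fusion bond C1a–C6b breaks, so the CH2 is taken into the former five-membered ring and ring C (O1–C2–C3–C4–C4a–C8a) appears by 5→6 expansion with its C4 ketone and a radical at C2; no ring is closed end to end. The closest known reaction types are the photoredox/nickel β-arylation of cyclopropanols with aryl bromides, the Saegusa and Dowd–Beckwith one-carbon ring expansions through 1-oxybicyclo[n.1.0]alkyl species (endocyclic scission), and the enantioselective nickel α-arylation of oxacycle radicals; what is new is their union on a cyclopropa[b]benzofuran. The regioselectivity needed (fusion bond, not C6b–CH2) is secured by O1, which makes the secondary C2 radical clearly more stable than the primary alternative, and any primary radical formed should return through the same cyclopropyloxy radical by 1,2-acyl shift faster than the dilute nickel complex traps it. The C2 stereocentre is new: both stereocentres of racemic 13 are erased in the planar radical, and the chiral bis(imidazoline)Ni(aryl) complex decides the configuration in radical capture/reductive elimination (enantioconvergent), with the ligand antipode chosen for 2S. Chemoselectivity rests on 13 being the most easily oxidised component, on the nucleophilic α-oxy radical ignoring the electron-rich prenyl alkene and on the capped phenol, and the medium is never basic enough for retro-oxa-Michael racemisation. The citric acid work-up removes the aryl TMS group of 15 and should give 16.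

**Compound list**
1 | 4,6-dimethoxybenzofuran-3(2H)-one | COc1cc(OC)c2c(c1)OCC2=O | starting material
2 | dichloro[(6-methoxy-3-oxo-2,3-dihydrobenzofuran-4-yl)oxy]borane | COc1cc(OB(Cl)Cl)c2c(c1)OCC2=O | intermediate
3 | 4-hydroxy-6-methoxybenzofuran-3(2H)-one | COc1cc(O)c2c(c1)OCC2=O | intermediate
4 | 3-chloro-3-methylbut-1-yne | C#CC(C)(C)Cl | starting material
5 | 6-methoxy-4-[(2-methylbut-3-yn-2-yl)oxy]benzofuran-3(2H)-one | COc1cc(OC(C)(C)C#C)c2c(c1)OCC2=O | intermediate
6 | triethylsilyl triflate | CC[Si](CC)(CC)OS(=O)(=O)C(F)(F)F | starting material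
7 | 6-methoxy-4-[(2-methylbut-3-yn-2-yl)oxy]-3-(triethylsilyloxy)benzofuran | COc1cc(OC(C)(C)C#C)c2c(O[Si](CC)(CC)CC)coc2c1 | intermediate
8 | diiodomethane | ICI | starting material
9 | rac-4-methoxy-6-[(2-methylbut-3-yn-2-yl)oxy]-6b-(triethylsilyloxy)-1a,6b-dihydro-1H-cyclopropa[b]benzofuran (cis-fused; one enantiomer drawn) | COc1cc(OC(C)(C)C#C)c2c(c1)O[C@H]1C[C@]12O[Si](CC)(CC)CC | intermediate
10 | rac-4-methoxy-6-[(2-methylbut-3-en-2-yl)oxy]-6b-(triethylsilyloxy)-1a,6b-dihydro-1H-cyclopropa[b]benzofuran (one enantiomer drawn) | COc1cc(OC(C)(C)C=C)c2c(c1)O[C@H]1C[C@]12O[Si](CC)(CC)CC | intermediate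
11 | N,O-bis(trimethylsilyl)acetamide | CC(=N[Si](C)(C)C)O[Si](C)(C)C | starting material
12 | rac-4-methoxy-5-(3-methylbut-2-en-1-yl)-6b-(triethylsilyloxy)-1a,6b-dihydro-1H-cyclopropa[b]benzofuran-6-ol (one enantiomer drawn) | COc1c(CC=C(C)C)c(O)c2c(c1)O[C@H]1C[C@]12O[Si](CC)(CC)CC | intermediate
13 | rac-4-methoxy-5-(3-methylbut-2-en-1-yl)-6b-(triethylsilyloxy)-6-(trimethylsilyloxy)-1a,6b-dihydro-1H-cyclopropa[b]benzofuran (one enantiomer drawn) | COc1c(CC=C(C)C)c(O[Si](C)(C)C)c2c(c1)O[C@H]1C[C@]12O[Si](CC)(CC)CC | intermediate
14 | 5-bromo-1,2,3-trimethoxybenzene | COc1cc(Br)cc(OC)c1OC | starting material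
15 | (2S)-7-methoxy-6-(3-methylbut-2-en-1-yl)-2-(3,4,5-trimethoxyphenyl)-5-(trimethylsilyloxy)chroman-4-one | COc1cc2c(c(O[Si](C)(C)C)c1CC=C(C)C)C(=O)C[C@@H](c1cc(OC)c(OC)c(OC)c1)O2 | intermediate
16 | artoflavanone, (2S)-5-hydroxy-7-methoxy-6-(3-methylbut-2-en-1-yl)-2-(3,4,5-trimethoxyphenyl)chroman-4-one | COc1cc2c(c(O)c1CC=C(C)C)C(=O)C[C@@H](c1cc(OC)c(OC)c(OC)c1)O2 | target

Total step count: 7. Longest linear sequence: 7 steps (1 to 16).

**Steps most likely to fail**

Step 7 (proposed new method).
- What may go wrong: β-hydride elimination of the alkylnickel species towards the chromone; capture of the primary radical before the 1,2-acyl shift; hydrogen abstraction by the C2 radical; weak facial discrimination at nickel; photo-oxidative erosion at the benzylic C2–H of the product.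
- Fallback with known chemistry, setting out from 9 and still using the same 5→6 expansion: a Saegusa ring expansion with FeCl3 in DMF at 0 °C should give 2-chloro-7-methoxy-5-[(2-methylbut-3-yn-2-yl)oxy]chroman-4-one F1. This loses HCl with NaOAc in MeOH to give 7-methoxy-5-[(2-methylbut-3-yn-2-yl)oxy]-4H-chromen-4-one F2. Lindlar semihydrogenation then gives 7-methoxy-5-[(2-methylbut-3-en-2-yl)oxy]-4H-chromen-4-one F3. A Hayashi–Miyaura rhodium-catalysed asymmetric 1,4-addition of 3,4,5-trimethoxyphenylboronic acid (Rh(I), electron-poor chiral biaryl diphosphine, toluene/H2O, rt) sets the stereocentre in (2S)-7-methoxy-5-[(2-methylbut-3-en-2-yl)oxy]-2-(3,4,5-trimethoxyphenyl)chroman-4-one F4. Heating F4 in toluene (aromatic Claisen rearrangement) comes back to the route at 16.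

Step 4.
- What may go wrong: sluggish methylene transfer to a double bond that is part of the benzofuran π system and flanked by two bulky oxygen substituents; zinc iodide-induced loss of the silyl group or isomerisation of the siloxycyclopropane.
- Fallback, setting out from 5: the lithium enolate (LDA, THF, −78 °C) is cyclopropanated with the oxygen-directed samarium carbenoid from SmI2/CH2I2 (cyclopropanol synthesis from enolates). This gives rac-4-methoxy-6-[(2-methylbut-3-yn-2-yl)oxy]-1a,6b-dihydro-1H-cyclopropa[b]benzofuran-6b-ol F5, which is silylated with TESCl/imidazole and comes back to the route at 9.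

Step 2.
- What may go wrong: competing deprotonation at the acidic C2 position, followed by C-alkylation or self-condensation of the benzofuranone.
- Fallback, setting out from 3, postpones the etherification until C2 is no longer acidic. Double silylation (TESOTf, Et3N) gives 6-methoxy-3,4-bis(triethylsilyloxy)benzofuran F6. Furukawa cyclopropanation gives rac-4-methoxy-6,6b-bis(triethylsilyloxy)-1a,6b-dihydro-1H-cyclopropa[b]benzofuran F7. Selective cleavage of the aryl silyl ether (LiOAc, moist DMF) gives rac-4-methoxy-6b-(triethylsilyloxy)-1a,6b-dihydro-1H-cyclopropa[b]benzofuran-6-ol F8. Palladium-catalysed O-allylation with tert-butyl (2-methylbut-3-en-2-yl) carbonate (Pd(PPh3)4, THF, 0 °C; Tsuji–Trost type, branched ether) comes back to the route at 10.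

**Further compounds**
F1 | step 7 | 2-chloro-7-methoxy-5-[(2-methylbut-3-yn-2-yl)oxy]chroman-4-one (racemic) | COc1cc(OC(C)(C)C#C)c2c(c1)OC(Cl)CC2=O
F2 | step 7 | 7-methoxy-5-[(2-methylbut-3-yn-2-yl)oxy]-4H-chromen-4-one | COc1cc(OC(C)(C)C#C)c2c(c1)OC=CC2=O
F3 | step 7 | 7-methoxy-5-[(2-methylbut-3-en-2-yl)oxy]-4H-chromen-4-one | COc1cc(OC(C)(C)C=C)c2c(c1)OC=CC2=O
F4 | step 7 | (2S)-7-methoxy-5-[(2-methylbut-3-en-2-yl)oxy]-2-(3,4,5-trimethoxyphenyl)chroman-4-one | COc1cc2c(c(OC(C)(C)C=C)c1)C(=O)C[C@@H](c1cc(OC)c(OC)c(OC)c1)O2
F5 | step 4 | rac-4-methoxy-6-[(2-methylbut-3-yn-2-yl)oxy]-1a,6b-dihydro-1H-cyclopropa[b]benzofuran-6b-ol (one enantiomer drawn) | COc1cc(OC(C)(C)C#C)c2c(c1)O[C@H]1C[C@]12O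
F6 | step 2 | 6-methoxy-3,4-bis(triethylsilyloxy)benzofuran | COc1cc(O[Si](CC)(CC)CC)c2c(O[Si](CC)(CC)CC)coc2c1
F7 | step 2 | rac-4-methoxy-6,6b-bis(triethylsilyloxy)-1a,6b-dihydro-1H-cyclopropa[b]benzofuran (one enantiomer drawn) | COc1cc(O[Si](CC)(CC)CC)c2c(c1)O[C@H]1C[C@]12O[Si](CC)(CC)CC
F8 | step 2 | rac-4-methoxy-6b-(triethylsilyloxy)-1a,6b-dihydro-1H-cyclopropa[b]benzofuran-6-ol (one enantiomer drawn) | COc1cc(O)c2c(c1)O[C@H]1C[C@]12O[Si](CC)(CC)CC
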